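The bicyclo[3.3.1]nonane is cut at C1–C8. Bridgehead C5, shared by rings A and B, lies between two oxygenated carbons (C4 and bridge carbonyl C9). It therefore maps onto the sp3 carbon of a 1,5-dimethoxycyclohexa-1,4-diene whose two enol ethers are diastereotopic. The precursor is that Birch diene carrying a prenyl group and an (R)-2,3-epoxy-3-methylbutyl chain on the same carbon. Lewis-acid opening of the epoxide at its tertiary carbon by one enol ether closes ring B, makes C1–C8, and fixes C1 and C5 from the lone epoxide stereocentre. C7 is later flattened to a methylene and reset endo by exo-face hydroboration, which also feeds the Suzuki coupling that completes the geranyl chain.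

Key step: step 6

Remark: bicyclic compounds are numbered C1 (bridgehead next to C8), C2–C4 (ring A arm), C5 (other bridgehead), C6–C8 (ring B arm), C9 (bridge); exo means pointing away from ring A, endo towards it; the target is drawn as the C4-enol of the given SMILES, although the β-triketone will equilibrate with its C2-enol.

Step 1
Reactants: 1 prenol
Product: 2 (R)-(3,3-dimethyloxiran-2-yl)methanol
Conditions: Ti(OiPr)4 (cat.), D-(−)-DIPT (cat.), t-BuOOH, 4 Å MS, CH2Cl2, −20 °C; non-aqueous work-up, distillation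
Reagents that add atoms: tert-butyl hydroperoxide CC(C)(C)OO
Why: Sharpless asymmetric epoxidation of a primary allylic alcohol, in which the D-(−)-tartrate catalyst delivers oxygen to the alkene face that gives the (R)-epoxide, the only stereocentre introduced by a chiral reagent in the route.

Step 2
Reactants: 2 (R)-(3,3-dimethyloxiran-2-yl)methanol
Product: 3 (R)-(3,3-dimethyloxiran-2-yl)methyl triflate
Conditions: Tf2O, 2,6-lutidine, CH2Cl2, −78 °C; used at once
Reagents that add atoms: triflic anhydride O=S(=O)(OS(=O)(=O)C(F)(F)F)C(F)(F)F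
Why: O-sulfonylation of the primary alcohol with a hindered base leaves the epoxide stereocentre untouched and gives an electrophile reactive enough for a tertiary carbanion at −78 °C.

Step 3
Reactants: 4 1,3-dimethoxybenzene
Product: 5 1,5-dimethoxycyclohexa-1,4-diene
Conditions: Li, NH3 (l), t-BuOH, THF, −78 → −33 °C
Reagents that add atoms: none
Why: Birch reduction keeps both remaining double bonds on the methoxy-bearing carbons and leaves a doubly allylic CH2 between the two enol ethers.

Step 4
Reactants: 5 1,5-dimethoxycyclohexa-1,4-diene; 6 prenyl bromide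
Product: 8 1,5-dimethoxy-6-prenylcyclohexa-1,4-diene, via 6-lithio-1,5-dimethoxycyclohexa-1,4-diene 7 (not isolated)
Conditions: t-BuLi, THF, −78 °C; then 6, −78 °C → rt
Reagents that add atoms: none
Why: Methoxy-directed deprotonation of the doubly allylic C6–H gives a pentadienyllithium that is alkylated at its central carbon by the allylic bromide (SN2 alkylation).

Step 5
Reactants: 8 1,5-dimethoxy-6-prenylcyclohexa-1,4-diene; 3 (R)-(3,3-dimethyloxiran-2-yl)methyl triflate
Product: 10 6-{[(2R)-3,3-dimethyloxiran-2-yl]methyl}-1,5-dimethoxy-6-prenylcyclohexa-1,4-diene, via lithiated prenyl diene 9 (not isolated)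
Conditions: s-BuLi, THF, −78 → −40 °C; then 3, THF, −78 °C
Reagents that add atoms: none
Why: A second deprotonation at C6 and SN2 displacement of the primary triflate, which is faster than epoxide opening, build the quaternary carbon; this carbon is not stereogenic because its two ring arms are identical, and the epoxide centre is not involved.

Step 6
Reactants: 10 6-{[(2R)-3,3-dimethyloxiran-2-yl]methyl}-1,5-dimethoxy-6-prenylcyclohexa-1,4-diene
Product: 12 (1S,5S,7R)-7-hydroxy-4-methoxy-8,8-dimethyl-5-prenylbicyclo[3.3.1]non-3-en-9-one (C7–OH exo), via internal C7–O–C9 methyl ketal 11 (not isolated)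
Conditions: TMSOTf (0.3 equiv), 2,6-lutidine (0.4 equiv), CH2Cl2, −78 °C; then Me2BBr (2 equiv), −78 °C; cannulate into THF–sat. aq NaHCO3
Reagents that add atoms: water O
Why: TMSOTf silylates the epoxide oxygen, the C8–O bond lengthens at the tertiary carbon, and the β-carbon of one methyl enol ether attacks C8 from the back, which forms C1–C8 and leaves an O-methyl oxocarbenium ion at C9. The closest known reaction type is the Lewis-acid epoxide-opening cyclisation of Birch-derived bis(methyl enol ethers) to bicyclo[3.3.1]nonanes, and ring B (C1, C9, C5, C6, C7, C8) closes in the 6-endo-tet mode because cationic character develops at tertiary C8 and not at secondary C7. The C9 cation has no α-hydrogen it can lose (C1 is a bridgehead, C5 is quaternary), so it should be caught by the C7 silyloxy oxygen after a chair-to-boat flip of ring B to give ketal 11 and return TMSOTf; Me2BBr is therefore added to the same flask to break the strained C9–O(C7) bond at −78 °C (haloborane acetal cleavage), and bicarbonate hydrolysis then releases the C9 ketone and the C7 alcohol. C5 is controlled by the (R)-epoxide carbon: only over one of the two diastereotopic enol ethers can the C5–C6–C7–C8 tether adopt a chair in which the C7 oxygen is equatorial and antiperiplanar to the forming bond, the other arm requiring a boat, and this choice makes C5 (S). C1 is controlled by C5, because the new bond must form on the ring face that carries the tether, so the one-carbon bridge is cis-fused and C1 becomes (S) with C7–O exo. The step needs group selectivity (secured by the chair preference), C- over O-alkylation (secured by the O-methyl groups) and enol ether over prenyl participation (secured by the far higher nucleophilicity of the enol ether), while the lutidine buffer and the basic quench keep the surviving C3=C4 enol ether intact.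

Step 7
Reactants: 12 (1S,5S,7R)-7-hydroxy-4-methoxy-8,8-dimethyl-5-prenylbicyclo[3.3.1]non-3-en-9-one
Product: 13 (1S,5S,7R)-4-methoxy-8,8-dimethyl-5-prenyl-7-(triethylsilyloxy)bicyclo[3.3.1]non-3-en-9-one
Conditions: TESOTf, 2,6-lutidine, CH2Cl2, −78 → 0 °C
Reagents that add atoms: triethylsilyl triflate CC[Si](CC)(CC)OS(=O)(=O)C(F)(F)F
Why: Silyl triflate silylation copes with the hindered equatorial C7 alcohol, C9 cannot enolise because both α-carbons are bridgeheads, and the buffered medium spares the enol ether.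

Step 8
Reactants: 13 (1S,5S,7R)-4-methoxy-8,8-dimethyl-5-prenyl-7-(triethylsilyloxy)bicyclo[3.3.1]non-3-en-9-one
Product: 14 (1R,5S,7R)-4-methoxy-8,8-dimethyl-5-prenyl-7-(triethylsilyloxy)bicyclo[3.3.1]non-3-ene-2,9-dione
Conditions: PhI(OAc)2, t-BuOOH, Cs2CO3, EtOAc, −20 → 0 °C
Reagents that add atoms: tert-butyl hydroperoxide CC(C)(C)OO
Why: Radical allylic oxidation (tert-butylperoxy radical, then Kornblum–DeLaMare-type collapse of the allylic peroxide) takes the weakest C–H bonds, those at C2 next to the electron-rich enol ether, and converts the enol ether into a robust vinylogous ester.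

Step 9
Reactants: 14 (1R,5S,7R)-4-methoxy-8,8-dimethyl-5-prenyl-7-(triethylsilyloxy)bicyclo[3.3.1]non-3-ene-2,9-dione
Product: 16 (1S,5S,7R)-4-methoxy-8,8-dimethyl-5-prenyl-7-(triethylsilyloxy)-3-(trimethylsilyl)bicyclo[3.3.1]non-3-ene-2,9-dione, via C3-lithio enone 15 (not isolated)
Conditions: LiTMP, TMSCl (in situ quench), THF, −78 °C
Reagents that add atoms: chlorotrimethylsilane C[Si](C)(C)Cl
Why: α-Lithiation of the β-methoxy enone at C3, the kinetically most accessible acidic site, with in situ silyl trapping blocks C3 so that the next base can only find C1–H.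

Step 10
Reactants: 16 (1S,5S,7R)-4-methoxy-8,8-dimethyl-5-prenyl-7-(triethylsilyloxy)-3-(trimethylsilyl)bicyclo[3.3.1]non-3-ene-2,9-dione; 6 prenyl bromide
Product: 18 (1S,5S,7R)-4-methoxy-8,8-dimethyl-1,5-diprenyl-7-(triethylsilyloxy)-3-(trimethylsilyl)bicyclo[3.3.1]non-3-ene-2,9-dione, via C1-lithio bridgehead species 17 (not isolated)
Conditions: LiTMP, THF, −78 → −40 °C; then 6, −78 °C → rt
Reagents that add atoms: none
Why: Bridgehead lithiation–alkylation works because C1–H lies between the C2 and C9 carbonyl groups, and the geometrically locked bridgehead carbanion can only react with retention, so prenyl replaces hydrogen without change of geometry at C1.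

Step 11
Reactants: 18 (1S,5S,7R)-4-methoxy-8,8-dimethyl-1,5-diprenyl-7-(triethylsilyloxy)-3-(trimethylsilyl)bicyclo[3.3.1]non-3-ene-2,9-dione
Product: 19 (1R,5S,7R)-7-hydroxy-4-methoxy-8,8-dimethyl-1,5-diprenylbicyclo[3.3.1]non-3-ene-2,9-dione
Conditions: TBAF, AcOH (one equiv of each per silyl group), THF, 0 °C → rt
Reagents that add atoms: none
Why: Fluoride cleaves the O–Si bond and protodesilylates the α-silyl enone in one operation, the acetic acid buffer guarding the non-enolisable β-diketone against retro-Claisen opening.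

Step 12
Reactants: 19 (1R,5S,7R)-7-hydroxy-4-methoxy-8,8-dimethyl-1,5-diprenylbicyclo[3.3.1]non-3-ene-2,9-dione
Product: 20 (1R,5S)-4-methoxy-8,8-dimethyl-1,5-diprenylbicyclo[3.3.1]non-3-ene-2,7,9-trione
Conditions: Dess–Martin periodinane, CH2Cl2, rt
Reagents that add atoms: none
Why: Dess–Martin oxidation of the secondary alcohol erases the C7 stereocentre under near-neutral conditions that leave the alkenes and the vinylogous ester alone.

Step 13
Reactants: 20 (1R,5S)-4-methoxy-8,8-dimethyl-1,5-diprenylbicyclo[3.3.1]non-3-ene-2,7,9-trione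
Product: 21 (1R,5S)-4-methoxy-8,8-dimethyl-7-methylidene-1,5-diprenylbicyclo[3.3.1]non-3-ene-2,9-dione
Conditions: Ph3PCH3Br, KOt-Bu, toluene, rt → 80 °C
Reagents that add atoms: methyltriphenylphosphonium bromide C[P+](c1ccccc1)(c1ccccc1)c1ccccc1.[Br-]
Why: Wittig methylenation is chemoselective because C9 now sits between two quaternary carbons and C2 is a vinylogous ester carbonyl, which leaves the C7 ketone with its CH2 neighbour as the only reactive carbonyl group.

Step 14
Reactants: 22 6-methylhept-5-en-2-one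
Product: 24 6-methylhept-5-en-1-yne, via enol diethyl phosphate 23 (not isolated)
Conditions: LDA (1.1 equiv), THF, −78 °C; ClP(O)(OEt)2, −78 °C → rt; LDA (2.3 equiv), −78 °C → rt; H2O
Reagents that add atoms: none
Why: Kinetic enolate O-phosphorylation followed by base-induced elimination of the enol phosphate is the standard conversion of a methyl ketone into a terminal alkyne.

Step 15
Reactants: 24 6-methylhept-5-en-1-yne
Product: 26 (E)-1-iodo-2,6-dimethylhepta-1,5-diene, via (E)-alkenyl dimethylalane 25 (not isolated)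
Conditions: Me3Al, Cp2ZrCl2 (cat.), CH2Cl2, 0 °C → rt; then I2, THF, −30 → 0 °C
Reagents that add atoms: trimethylaluminium C[Al](C)C; iodine II
Why: Negishi zirconium-catalysed carboalumination adds methyl and aluminium syn across the alkyne with aluminium at the terminus, and iodinolysis with retention gives the (E)-iodide.

Step 16
Reactants: 21 (1R,5S)-4-methoxy-8,8-dimethyl-7-methylidene-1,5-diprenylbicyclo[3.3.1]non-3-ene-2,9-dione; 26 (E)-1-iodo-2,6-dimethylhepta-1,5-diene
Product: 28 (1R,5S,7S)-7-geranyl-4-methoxy-8,8-dimethyl-1,5-diprenylbicyclo[3.3.1]non-3-ene-2,9-dione (geranyl endo), via endo B-alkyl-9-BBN 27 (not isolated)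
Conditions: 9-BBN dimer, THF, 0 °C → rt; then 26, Pd(dppf)Cl2 (cat.), AsPh3 (cat.), Cs2CO3, DMF–H2O, rt
Reagents that add atoms: none
Why: 9-BBN should add only to the 1,1-disubstituted C7 methylene (trisubstituted alkenes and the crowded carbonyl groups react far more slowly) and must approach the convex exo face because ring A shields the endo face, so hydrogen lands exo on C7 and the CH2–B arm is pushed endo (7S), after which B-alkyl Suzuki–Miyaura coupling with 26 proceeds with retention of the (E)-geometry.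

Step 17
Reactants: 29 3,4-dihydroxybenzoic acid
Product: 30 tert-butyldimethylsilyl 3,4-bis(tert-butyldimethylsilyloxy)benzoate
Conditions: TBSCl (3.5 equiv), imidazole, DMF, rt
Reagents that add atoms: tert-butyldimethylsilyl chloride CC(C)(C)[Si](C)(C)Cl
Why: Exhaustive imidazole-promoted silylation masks both phenols and converts the acid into its silyl ester.

Step 18
Reactants: 30 tert-butyldimethylsilyl 3,4-bis(tert-butyldimethylsilyloxy)benzoate
Product: 31 3,4-bis(tert-butyldimethylsilyloxy)benzoyl chloride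
Conditions: (COCl)2, DMF (cat.), CH2Cl2, 0 °C → rt
Reagents that add atoms: oxalyl chloride O=C(Cl)C(=O)Cl
Why: Silyl esters are converted by oxalyl chloride and catalytic DMF (Vilsmeier-type activation) into acid chlorides without release of HCl, so the aryl silyl ethers survive.

Step 19
Reactants: 28 (1R,5S,7S)-7-geranyl-4-methoxy-8,8-dimethyl-1,5-diprenylbicyclo[3.3.1]non-3-ene-2,9-dione; 31 3,4-bis(tert-butyldimethylsilyloxy)benzoyl chloride
Product: 33 (1S,5S,7S)-3-[3,4-bis(tert-butyldimethylsilyloxy)benzoyl]-7-geranyl-4-methoxy-8,8-dimethyl-1,5-diprenylbicyclo[3.3.1]non-3-ene-2,9-dione, via C3-lithio enone 32 (not isolated)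
Conditions: LiTMP, THF, −78 °C; then 31, −78 → −40 °C
Reagents that add atoms: none
Why: With both bridgeheads quaternary, C3–H is the only acidic site, and the vinyllithium formed by LiTMP is acylated by the aroyl chloride (α-lithiation–acylation of a β-alkoxy enone).

Step 20
Reactants: 33 (1S,5S,7S)-3-[3,4-bis(tert-butyldimethylsilyloxy)benzoyl]-7-geranyl-4-methoxy-8,8-dimethyl-1,5-diprenylbicyclo[3.3.1]non-3-ene-2,9-dione
Product: 35 (1S,5S,7S)-3-(3,4-dihydroxybenzoyl)-7-geranyl-4-hydroxy-8,8-dimethyl-1,5-diprenylbicyclo[3.3.1]non-3-ene-2,9-dione (CNP0182339.2), via lithium enolate 34 (not isolated)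
Conditions: LiCl, DMSO, 120 °C, Ar; cool, THF, Et3N·3HF, rt
Reagents that add atoms: none
Why: Chloride dealkylates the vinylogous methyl ester by SN2 attack at the methyl group (Krapcho-type cleavage), and fluoride then removes both aryl silyl ethers under non-acidic, non-oxidising conditions that spare the trisubstituted alkenes and touch no stereocentre.

Compound list
1 | prenol (3-methylbut-2-en-1-ol) | CC(C)=CCO | starting material
2 | (R)-(3,3-dimethyloxiran-2-yl)methanol | CC1(C)O[C@@H]1CO | intermediate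
3 | (R)-(3,3-dimethyloxiran-2-yl)methyl triflate | CC1(C)O[C@@H]1COS(=O)(=O)C(F)(F)F | intermediate
4 | 1,3-dimethoxybenzene | COc1cccc(OC)c1 | starting material
5 | 1,5-dimethoxycyclohexa-1,4-diene | COC1=CCC=C(OC)C1 | intermediate
6 | prenyl bromide | CC(C)=CCBr | starting material
7 | 6-lithio-1,5-dimethoxycyclohexa-1,4-diene | [Li]C1C(OC)=CCC=C1OC | intermediate
8 | 1,5-dimethoxy-6-prenylcyclohexa-1,4-diene | CC(C)=CCC1C(OC)=CCC=C1OC | intermediate
9 | lithiated prenyl diene (6-lithio-1,5-dimethoxy-6-prenylcyclohexa-1,4-diene) | [Li]C1(CC=C(C)C)C(OC)=CCC=C1OC | intermediate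
10 | 6-{[(2R)-3,3-dimethyloxiran-2-yl]methyl}-1,5-dimethoxy-6-prenylcyclohexa-1,4-diene | CC1(C)O[C@@H]1CC1(CC=C(C)C)C(OC)=CCC=C1OC | intermediate
11 | internal C7–O–C9 methyl ketal: 7,9-epoxy-4,9-dimethoxy-8,8-dimethyl-5-prenylbicyclo[3.3.1]non-3-ene, oxygen bridge on the ring B side of C9, C1/C5/C7 as in 12 | O3[C@@H]1C[C@]2(CC=C(C)C)[C@@]3(OC)[C@@H](CC=C2OC)C1(C)C | intermediate
12 | (1S,5S,7R)-7-hydroxy-4-methoxy-8,8-dimethyl-5-prenylbicyclo[3.3.1]non-3-en-9-one, OH exo | O[C@@H]1C[C@]2(CC=C(C)C)C(=O)[C@@H](CC=C2OC)C1(C)C | intermediate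
13 | (1S,5S,7R)-4-methoxy-8,8-dimethyl-5-prenyl-7-(triethylsilyloxy)bicyclo[3.3.1]non-3-en-9-one | CC[Si](CC)(CC)O[C@@H]1C[C@]2(CC=C(C)C)C(=O)[C@@H](CC=C2OC)C1(C)C | intermediate
14 | (1R,5S,7R)-4-methoxy-8,8-dimethyl-5-prenyl-7-(triethylsilyloxy)bicyclo[3.3.1]non-3-ene-2,9-dione | CC[Si](CC)(CC)O[C@@H]1C[C@]2(CC=C(C)C)C(=O)[C@@H](C(=O)C=C2OC)C1(C)C | intermediate
15 | C3-lithio enone derived from 14 | CC[Si](CC)(CC)O[C@@H]1C[C@]2(CC=C(C)C)C(=O)[C@@H](C(=O)C([Li])=C2OC)C1(C)C | intermediate
16 | (1S,5S,7R)-4-methoxy-8,8-dimethyl-5-prenyl-7-(triethylsilyloxy)-3-(trimethylsilyl)bicyclo[3.3.1]non-3-ene-2,9-dione | CC[Si](CC)(CC)O[C@@H]1C[C@]2(CC=C(C)C)C(=O)[C@@H](C(=O)C([Si](C)(C)C)=C2OC)C1(C)C | intermediate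
17 | C1-lithio bridgehead species derived from 16 | CC[Si](CC)(CC)O[C@@H]1C[C@]2(CC=C(C)C)C(=O)[C@@]([Li])(C(=O)C([Si](C)(C)C)=C2OC)C1(C)C | intermediate
18 | (1S,5S,7R)-4-methoxy-8,8-dimethyl-1,5-diprenyl-7-(triethylsilyloxy)-3-(trimethylsilyl)bicyclo[3.3.1]non-3-ene-2,9-dione | CC[Si](CC)(CC)O[C@@H]1C[C@]2(CC=C(C)C)C(=O)[C@@](CC=C(C)C)(C(=O)C([Si](C)(C)C)=C2OC)C1(C)C | intermediate
19 | (1R,5S,7R)-7-hydroxy-4-methoxy-8,8-dimethyl-1,5-diprenylbicyclo[3.3.1]non-3-ene-2,9-dione | O[C@@H]1C[C@]2(CC=C(C)C)C(=O)[C@@](CC=C(C)C)(C(=O)C=C2OC)C1(C)C | intermediate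
20 | (1R,5S)-4-methoxy-8,8-dimethyl-1,5-diprenylbicyclo[3.3.1]non-3-ene-2,7,9-trione | O=C1C[C@]2(CC=C(C)C)C(=O)[C@@](CC=C(C)C)(C(=O)C=C2OC)C1(C)C | intermediate
21 | (1R,5S)-4-methoxy-8,8-dimethyl-7-methylidene-1,5-diprenylbicyclo[3.3.1]non-3-ene-2,9-dione | C=C1C[C@]2(CC=C(C)C)C(=O)[C@@](CC=C(C)C)(C(=O)C=C2OC)C1(C)C | intermediate
22 | 6-methylhept-5-en-2-one | CC(=O)CCC=C(C)C | starting material
23 | enol diethyl phosphate: diethyl 6-methylhepta-1,5-dien-2-yl phosphate | C=C(CCC=C(C)C)OP(=O)(OCC)OCC | intermediate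
24 | 6-methylhept-5-en-1-yne | C#CCCC=C(C)C | intermediate
25 | (E)-alkenyl dimethylalane: (E)-(2,6-dimethylhepta-1,5-dienyl)dimethylaluminium | CC(C)=CCC/C(C)=C/[Al](C)C | intermediate
26 | (E)-1-iodo-2,6-dimethylhepta-1,5-diene | CC(C)=CCC/C(C)=C/I | intermediate
27 | endo B-alkyl-9-BBN: 21 with H exo and CH2–(9-BBN) endo at C7 | C(B1C2CCCC1CCC2)[C@H]3C[C@]4(CC=C(C)C)C(=O)[C@@](CC=C(C)C)(C(=O)C=C4OC)C3(C)C | intermediate
28 | (1R,5S,7S)-7-geranyl-4-methoxy-8,8-dimethyl-1,5-diprenylbicyclo[3.3.1]non-3-ene-2,9-dione, geranyl endo | CC(C)=CCC/C(C)=C/C[C@H]1C[C@]2(CC=C(C)C)C(=O)[C@@](CC=C(C)C)(C(=O)C=C2OC)C1(C)C | intermediate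
29 | 3,4-dihydroxybenzoic acid | O=C(O)c1ccc(O)c(O)c1 | starting material
30 | tert-butyldimethylsilyl 3,4-bis(tert-butyldimethylsilyloxy)benzoate | CC(C)(C)[Si](C)(C)OC(=O)c1ccc(O[Si](C)(C)C(C)(C)C)c(O[Si](C)(C)C(C)(C)C)c1 | intermediate
31 | 3,4-bis(tert-butyldimethylsilyloxy)benzoyl chloride | O=C(Cl)c1ccc(O[Si](C)(C)C(C)(C)C)c(O[Si](C)(C)C(C)(C)C)c1 | intermediate
32 | C3-lithio enone derived from 28 | CC(C)=CCC/C(C)=C/C[C@H]1C[C@]2(CC=C(C)C)C(=O)[C@@](CC=C(C)C)(C(=O)C([Li])=C2OC)C1(C)C | intermediate
33 | (1S,5S,7S)-3-[3,4-bis(tert-butyldimethylsilyloxy)benzoyl]-7-geranyl-4-methoxy-8,8-dimethyl-1,5-diprenylbicyclo[3.3.1]non-3-ene-2,9-dione | CC(C)=CCC/C(C)=C/C[C@H]1C[C@]2(CC=C(C)C)C(=O)[C@@](CC=C(C)C)(C(=O)C(C(=O)c3ccc(O[Si](C)(C)C(C)(C)C)c(O[Si](C)(C)C(C)(C)C)c3)=C2OC)C1(C)C | intermediate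
34 | lithium enolate of the bis-silylated target (C4–OLi) | CC(C)=CCC/C(C)=C/C[C@H]1C[C@]2(CC=C(C)C)C(=O)[C@@](CC=C(C)C)(C(=O)C(C(=O)c3ccc(O[Si](C)(C)C(C)(C)C)c(O[Si](C)(C)C(C)(C)C)c3)=C2O[Li])C1(C)C | intermediate
35 | (1S,5S,7S)-3-(3,4-dihydroxybenzoyl)-7-geranyl-4-hydroxy-8,8-dimethyl-1,5-diprenylbicyclo[3.3.1]non-3-ene-2,9-dione | CC(C)=CCC/C(C)=C/C[C@H]1C[C@]2(CC=C(C)C)C(=O)[C@@](CC=C(C)C)(C(=O)C(C(=O)c3ccc(O)c(O)c3)=C2O)C1(C)C | target

Total step count: 20.
Longest linear sequence: 14 steps (3–13, 16, 19, 20) from 1,3-dimethoxybenzene.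

Steps most likely to fail

**Step 6.** The cyclisation itself has close analogy. The weak point is the release of the internal ketal in the same flask. The surviving C3=C4 enol ether may be protonated and hydrolysed, or the cleavage may stall because the bromoborane is tied up by lutidine.

The fallback sets out from 11, which is now isolated after the TMSOTf stage by a bicarbonate quench.
- Allylic oxidation under the conditions of step 8 should give the ketal enone F1, in which the fragile enol ether has become an acid-tolerant vinylogous ester.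
- Me2BBr in CH2Cl2 at −78 °C followed by bicarbonate then opens the ketal to the hydroxy enone F2.
- Silylation with TESOTf and 2,6-lutidine comes back to the route at 14.

**Step 10.** SN2 capture of the crowded C1 carbanion next to the C8 gem-dimethyl group may be too slow. Proton return or decomposition of the bridgehead anion would then win over alkylation.

The fallback sets out from 16.
- The lithio species 17 is quenched with iodine, a much smaller electrophile, to give the bridgehead iodide F3.
- Keck radical allylation (allyltributylstannane, Et3B, air, benzene) replaces iodine with retention enforced by the cage and gives the C1-allyl compound F4.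
- Cross metathesis with 2-methyl-2-butene (second-generation Grubbs catalyst, CH2Cl2, 40 °C) converts allyl into prenyl and comes back to the route at 18.

**Step 16.** Hydroboration of the neopentylic methylene may be slow enough for the dialkylborane to reduce the C2 or C9 carbonyl group. Transmetalation of the crowded endo alkyl group to palladium may also be sluggish.

The fallback sets out from 21.
- Rhodium-catalysed hydroboration (RhCl(PPh3)3, catecholborane, THF, rt) tolerates ketones and still has to come from the exo face. It gives the endo catechol boronate F5.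
- Buffered H2O2 oxidises F5 to the endo primary alcohol F6.
- Appel iodination (I2, PPh3, imidazole) gives the primary iodide F7.
- Zinc insertion (Zn dust, LiCl, THF) gives the alkylzinc iodide F8.
- Negishi coupling of F8 with 26 (Pd(dppf)Cl2, THF, rt) comes back to the route at 28.

Further compounds
F1 | step 6 | ketal enone (7,9-epoxy-4,9-dimethoxy-8,8-dimethyl-5-prenylbicyclo[3.3.1]non-3-en-2-one) | O3[C@@H]1C[C@]2(CC=C(C)C)[C@@]3(OC)[C@@H](C(=O)C=C2OC)C1(C)C
F2 | step 6 | hydroxy enone ((1R,5S,7R)-7-hydroxy-4-methoxy-8,8-dimethyl-5-prenylbicyclo[3.3.1]non-3-ene-2,9-dione) | O[C@@H]1C[C@]2(CC=C(C)C)C(=O)[C@@H](C(=O)C=C2OC)C1(C)C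
F3 | step 10 | bridgehead iodide (C1–I analogue of 18) | CC[Si](CC)(CC)O[C@@H]1C[C@]2(CC=C(C)C)C(=O)[C@@](I)(C(=O)C([Si](C)(C)C)=C2OC)C1(C)C
F4 | step 10 | C1-allyl compound (allyl analogue of 18) | CC[Si](CC)(CC)O[C@@H]1C[C@]2(CC=C(C)C)C(=O)[C@@](CC=C)(C(=O)C([Si](C)(C)C)=C2OC)C1(C)C
F5 | step 16 | endo catechol boronate | C(B1Oc2ccccc2O1)[C@H]3C[C@]4(CC=C(C)C)C(=O)[C@@](CC=C(C)C)(C(=O)C=C4OC)C3(C)C
F6 | step 16 | endo primary alcohol (C7–CH2OH) | OC[C@H]1C[C@]2(CC=C(C)C)C(=O)[C@@](CC=C(C)C)(C(=O)C=C2OC)C1(C)C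
F7 | step 16 | primary iodide (C7–CH2I) | IC[C@H]1C[C@]2(CC=C(C)C)C(=O)[C@@](CC=C(C)C)(C(=O)C=C2OC)C1(C)C
F8 | step 16 | alkylzinc iodide (C7–CH2ZnI) | I[Zn]C[C@H]1C[C@]2(CC=C(C)C)C(=O)[C@@](CC=C(C)C)(C(=O)C=C2OC)C1(C)C
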